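**Retrosynthetic overview**
1. Rhodisin ⇒ its hexadeca-O-benzyl ether; global hydrogenolysis is the last step.
2. The benzylated dimer ⇒ two molecules of one monomer, octa-O-benzyl-EGCG, by cutting the C4–C8' interflavan bond back to two C–H partners. DDQ hydride abstraction dearomatises ring A of one molecule to a para-quinone-methide cation; the second, still aromatic molecule captures it at C8, anti to the 3-O-gallate, which sets C4.
3. Octa-O-benzyl-EGCG ⇒ penta-O-benzyl-epigallocatechin + 3,4,5-tris(benzyloxy)benzoic acid (ester bond); the former ⇒ (−)-epigallocatechin + benzyl bromide (commodity aromatic).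
4. Ring order: no ring is built. All eight rings and four of the five stereocentres come intact from the tea catechin; only the C4–C8' bond and C4 are made.

Assumption: the SMILES is read as (−)-epigallocatechin 3-O-gallate-(4β→8)-(−)-epigallocatechin 3-O-gallate (upper unit 2R,3R,4R; lower unit 2R,3R); (−)-epigallocatechin and 3,4,5-tris(benzyloxy)benzoic acid are taken as catalogue compounds. Reagents that leave no atoms in a product (bases, DCC, DDQ, H2, catalysts) are not numbered.

**Step 1**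
Reactants: 1 (−)-epigallocatechin (EGC); 2 benzyl bromide
Product: 3 5,7,3',4',5'-penta-O-benzyl-(−)-epigallocatechin [(2R,3R)-5,7-bis(benzyloxy)-2-[3,4,5-tris(benzyloxy)phenyl]chroman-3-ol]
Conditions: BnBr (5.5 equiv), K2CO3 (7 equiv), degassed DMF, Ar, −10 °C → rt, 16 h
Reagents that add atoms: benzyl bromide (2), BrCc1ccccc1
Why: fivefold Williamson etherification in which carbonate deprotonates only the five phenols and not the secondary 3-OH, under oxygen-free, unheated conditions that do not open the pyran ring or epimerise C2 or C3.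

**Step 2**
Reactants: 3 5,7,3',4',5'-penta-O-benzyl-(−)-epigallocatechin; 4 3,4,5-tris(benzyloxy)benzoic acid
Product: 5 octa-O-benzyl-EGCG [(2R,3R)-5,7-bis(benzyloxy)-2-[3,4,5-tris(benzyloxy)phenyl]chroman-3-yl 3,4,5-tris(benzyloxy)benzoate]
Conditions: 4 (1.5 equiv), DCC (1.6 equiv), DMAP (0.3 equiv), CH2Cl2, 0 °C → rt, 18 h
Reagents that add atoms: 3,4,5-tris(benzyloxy)benzoic acid (4), OC(=O)c1cc(OCc2ccccc2)c(OCc2ccccc2)c(OCc2ccccc2)c1
Why: Steglich esterification of the only free hydroxyl (the axial 3-OH) through the DMAP acylpyridinium of 4; the C3–O bond is not touched, so C3 is retained.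

**Step 3**
Reactants: 5 octa-O-benzyl-EGCG (two molecules; 4 equiv of 5 per DDQ)
Product: 8 hexadeca-O-benzylrhodisin [octa-O-benzyl-EGCG-(4β→8)-octa-O-benzyl-EGCG; upper unit 2R,3R,4R; lower unit 2R,3R], via ring-A quinone-methide oxocarbenium ion pair 6 (not isolated), via C4–O DDQH adduct 7 (not isolated)
Conditions: DDQ (0.25 equiv per 5, added over 1 h), anhydrous CH2Cl2, rt, 2 h; then BF3·OEt2 (0.1 equiv), −78 → −30 °C; aq. NaHCO3 quench; unreacted 5 recovered and recycled
Reagents that add atoms: none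
Why: Proposed new method: a one-pot cross-dehydrogenative Friedel–Crafts dimerisation in which DDQ abstracts the pseudo-axial C4 hydride of one molecule of 5 and so dearomatises ring A to the 7-benzyloxonium para-quinone methide 6 (resting in part as the labile C4–O adduct 7, which BF3·OEt2 re-ionises once DDQ is spent), and the rearomatising cation is attacked by C8 (the less hindered, most nucleophilic ring-A position) of a second, still aromatic molecule of 5 on the β face, anti to the 2-aryl and 3-O-galloyl groups and opposite the gallate carbonyl that can bridge the α face as a dioxolanylium, which sets C4 as R (3,4-trans, 4β→8), while substoichiometric DDQ and the hindered, quasi-equatorial C4–H of 8 hold back over-oxidation and trimer formation; the closest known reactions are the DDQ-mediated C4-alkoxylation of O-benzylated flavan-3-ols and the Lewis-acid coupling of the resulting flavan-4-yl cations with C8 of a second flavan.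

**Step 4**
Reactants: 8 hexadeca-O-benzylrhodisin
Product: 9 rhodisin
Conditions: H2 (1 atm), Pd(OH)2/C, THF/MeOH/H2O (20:1:1), rt, 12 h; filter, Sephadex LH-20 (MeOH), lyophilise
Reagents that add atoms: none
Why: catalytic hydrogenolysis of the sixteen aryl benzyl ethers under neutral, room-temperature conditions that leave the two gallate esters, the cyclic C2–O1 ethers, the C4–C8' bond and all five stereocentres untouched.

**Compound list**
1 | (−)-epigallocatechin (EGC), (2R,3R), 2,3-cis | O[C@@H]1Cc2c(O)cc(O)cc2O[C@@H]1c1cc(O)c(O)c(O)c1 | starting material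
2 | benzyl bromide | BrCc1ccccc1 | starting material
3 | 5,7,3',4',5'-penta-O-benzyl-(−)-epigallocatechin, (2R,3R) | O[C@@H]1Cc2c(OCc3ccccc3)cc(OCc3ccccc3)cc2O[C@@H]1c1cc(OCc2ccccc2)c(OCc2ccccc2)c(OCc2ccccc2)c1 | intermediate
4 | 3,4,5-tris(benzyloxy)benzoic acid | OC(=O)c1cc(OCc2ccccc2)c(OCc2ccccc2)c(OCc2ccccc2)c1 | starting material
5 | octa-O-benzyl-EGCG, (2R,3R) | O=C(O[C@@H]1Cc2c(OCc3ccccc3)cc(OCc3ccccc3)cc2O[C@@H]1c1cc(OCc2ccccc2)c(OCc2ccccc2)c(OCc2ccccc2)c1)c1cc(OCc2ccccc2)c(OCc2ccccc2)c(OCc2ccccc2)c1 | intermediate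
6 | ring-A-dearomatised 7-benzyloxonium para-quinone methide of 5 (C4=C4a; C2, C3 unchanged), ion pair with the DDQ hydroquinone monoanion | O=C(O[C@@H]1C=C2C(OCc3ccccc3)=CC(=[O+]Cc3ccccc3)C=C2O[C@@H]1c1cc(OCc2ccccc2)c(OCc2ccccc2)c(OCc2ccccc2)c1)c1cc(OCc2ccccc2)c(OCc2ccccc2)c(OCc2ccccc2)c1.[O-]c1c(Cl)c(Cl)c(O)c(C#N)c1C#N | intermediate
7 | 4β-(2,3-dichloro-5,6-dicyano-4-hydroxyphenoxy)-octa-O-benzyl-EGCG (3,4-trans C4–O adduct) | O=C(O[C@@H]1[C@@H](Oc2c(Cl)c(Cl)c(O)c(C#N)c2C#N)c2c(OCc3ccccc3)cc(OCc3ccccc3)cc2O[C@@H]1c1cc(OCc2ccccc2)c(OCc2ccccc2)c(OCc2ccccc2)c1)c1cc(OCc2ccccc2)c(OCc2ccccc2)c(OCc2ccccc2)c1 | intermediate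
8 | hexadeca-O-benzylrhodisin: octa-O-benzyl-EGCG-(4β→8)-octa-O-benzyl-EGCG; upper unit 2R,3R,4R (2,3-cis, 3,4-trans), lower unit 2R,3R | O=C(O[C@@H]1[C@@H](c2c(OCc4ccccc4)cc(OCc4ccccc4)c3c2O[C@H](c2cc(OCc4ccccc4)c(OCc4ccccc4)c(OCc4ccccc4)c2)[C@H](OC(=O)c2cc(OCc4ccccc4)c(OCc4ccccc4)c(OCc4ccccc4)c2)C3)c2c(OCc4ccccc4)cc(OCc4ccccc4)cc2O[C@@H]1c1cc(OCc2ccccc2)c(OCc2ccccc2)c(OCc2ccccc2)c1)c1cc(OCc2ccccc2)c(OCc2ccccc2)c(OCc2ccccc2)c1 | intermediate
9 | rhodisin: EGCG-(4β→8)-EGCG; upper unit 2R,3R,4R, lower unit 2R,3R | O=C(O[C@@H]1[C@@H](c2c(O)cc(O)c3c2O[C@H](c2cc(O)c(O)c(O)c2)[C@H](OC(=O)c2cc(O)c(O)c(O)c2)C3)c2c(O)cc(O)cc2O[C@@H]1c1cc(O)c(O)c(O)c1)c1cc(O)c(O)c(O)c1 | target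

**Totals**
Total step count: 4. Longest linear sequence: 4 steps (1 → 3 → 5 → 8 → 9).

**Steps most likely to fail, with fallbacks**

Step 3 (highest risk). The 3-O-acyl group may slow hydride abstraction, the cation may stay as the C4–O adduct, and C6 isomers or trimers may form. The fallback sets out from 3 and comes back to the route at 8. It separates oxidation from C–C bond formation and does the oxidation on the free 3-ol, where C4 hydride abstraction is established. Part of 3 is oxidised with DDQ in CH2Cl2 containing 2-ethoxyethanol at rt to the isolable 4β-(2-ethoxyethoxy)-5,7,3',4',5'-penta-O-benzyl-(−)-epigallocatechin F1. O3 of F1 is then acylated with acid 4 (DCC, DMAP, CH2Cl2) to give 4β-(2-ethoxyethoxy)-octa-O-benzyl-EGCG F2. Finally F2 is ionised with TMSOTf (0.1 equiv) in CH2Cl2 at −78 °C in the presence of 5 (4 equiv) as the C8 nucleophile, which gives 8 with the same anti (4β) selectivity.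

Step 1 (second). The pyrogallol-type polyphenolate can autoxidise under base, C-benzylate at C6/C8 or epimerise at C2. The fallback sets out from 1 and comes back to the route at 3. Compound 1 is peracetylated (Ac2O, pyridine, rt) to the air-stable (−)-epigallocatechin hexaacetate F3. F3 then undergoes one-pot deacetylation–benzylation (NaH, benzyl bromide 2, DMF, 5 equiv H2O added slowly, 0 °C). Each phenoxide is unmasked by in-situ hydroxide and benzylated at once, so no free polyphenolate accumulates, while the slower-reacting secondary acetate is kept; the product is 3-O-acetyl-5,7,3',4',5'-penta-O-benzyl-(−)-epigallocatechin F4. Mild methanolysis of F4 (K2CO3, MeOH/THF, rt) removes the 3-O-acetate and gives 3.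

Step 4 (third). Sixteen-fold hydrogenolysis may stall at partly benzylated, poorly soluble stages or be poisoned by traces of chlorinated by-products. The fallback sets out from 8 and comes back to the route at 9. It replaces reductive cleavage by non-reductive Lewis-acid debenzylation with a cation scavenger: BCl3 (excess) and pentamethylbenzene in CH2Cl2 at −78 °C, then MeOH quench. This cleaves the aryl benzyl ethers by C–O heterolysis, and the low temperature is intended to spare the gallate esters and the acid-sensitive interflavan bond. New compounds: none F0.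

**Further compounds**
F1 | step 3 | 4β-(2-ethoxyethoxy)-5,7,3',4',5'-penta-O-benzyl-(−)-epigallocatechin (2,3-cis, 3,4-trans) | O[C@@H]1[C@@H](OCCOCC)c2c(OCc3ccccc3)cc(OCc3ccccc3)cc2O[C@@H]1c1cc(OCc2ccccc2)c(OCc2ccccc2)c(OCc2ccccc2)c1
F2 | step 3 | 4β-(2-ethoxyethoxy)-octa-O-benzyl-EGCG (2,3-cis, 3,4-trans) | O=C(O[C@@H]1[C@@H](OCCOCC)c2c(OCc3ccccc3)cc(OCc3ccccc3)cc2O[C@@H]1c1cc(OCc2ccccc2)c(OCc2ccccc2)c(OCc2ccccc2)c1)c1cc(OCc2ccccc2)c(OCc2ccccc2)c(OCc2ccccc2)c1
F3 | step 1 | (−)-epigallocatechin hexaacetate, (2R,3R) | CC(=O)O[C@@H]1Cc2c(OC(C)=O)cc(OC(C)=O)cc2O[C@@H]1c1cc(OC(C)=O)c(OC(C)=O)c(OC(C)=O)c1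
F4 | step 1 | 3-O-acetyl-5,7,3',4',5'-penta-O-benzyl-(−)-epigallocatechin, (2R,3R) | CC(=O)O[C@@H]1Cc2c(OCc3ccccc3)cc(OCc3ccccc3)cc2O[C@@H]1c1cc(OCc2ccccc2)c(OCc2ccccc2)c(OCc2ccccc2)c1
F0 | step 4 | none | none
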